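The trimer is cut at the two bonds that join each bridge CH2 to C5 of a terminal ring A (C1 butyryl, C3 methyl, oxygen on C2, C4, C6). C5 is a fully substituted carbon that can be marked in advance with bromine. The two A rings are identical and hang from C3 and C5 of central ring B. One two-directional sp3–sp2 Negishi coupling therefore forms both bonds at once, with every connection dictated by the positions of halogen and metal. The nucleophile is the tri-O-benzyl butyrophenone of ring B bearing two CH2ZnCl arms. The electrophile is the tri-O-benzyl ring A ketone brominated at C5. Hydrogenolysis then frees all nine phenols.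

Key step: step 10

Remark: the target has no stereocentre and is treated as the all-phenol tautomer drawn; the bis(benzylic zinc) reagent is written as RZnCl although in THF it is present as its LiCl adduct.

**Step 1**
Reactants: 1 2-methylphloroglucinol (2-methylbenzene-1,3,5-triol); 2 butyryl chloride
Product: 3 1-(2,4,6-trihydroxy-3-methylphenyl)butan-1-one
Conditions: 2 (1.05 equiv), AlCl3 (3.5 equiv), CH2Cl2/PhNO2, 0 → 40 °C; then ice/1 M HCl
Reagents that add atoms: butyryl chloride (2), CCCC(Cl)=O
Why: Friedel–Crafts acylation: the two free positions of 1 are equivalent, so only one monoketone can form, and the chelated aryl ketone damps the ring enough for one equivalent of 2 to stop at monoacylation.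

**Step 2**
Reactants: 3 1-(2,4,6-trihydroxy-3-methylphenyl)butan-1-one; 4 benzyl bromide
Product: 5 1-[2,4,6-tris(benzyloxy)-3-methylphenyl]butan-1-one
Conditions: 4 (3.6 equiv), K2CO3 (5 equiv), DMF, 65 °C
Reagents that add atoms: benzyl bromide (4), BrCc1ccccc1
Why: Threefold Williamson etherification: carbonate in a dipolar aprotic solvent favours attack through oxygen over C5, and warming brings the two hydrogen-bonded ortho phenols to reaction.

**Step 3**
Reactants: 5 1-[2,4,6-tris(benzyloxy)-3-methylphenyl]butan-1-one
Product: 6 1-[2,4,6-tris(benzyloxy)-3-bromo-5-methylphenyl]butan-1-one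
Conditions: NBS (1.05 equiv), MeCN, 0 °C → rt, dark
Reagents that add atoms: N-bromosuccinimide, O=C1CCC(=O)N1Br
Why: Electrophilic aromatic bromination: C5 is the only unsubstituted carbon of a ring activated by three alkoxy groups and lies meta to the ketone, while a polar solvent and exclusion of light suppress radical attack on the benzylic and methyl C–H bonds.

**Step 4**
Reactants: 7 phloroglucinol (benzene-1,3,5-triol)
Product: 9 2,4,6-trihydroxybenzene-1,3-dicarbaldehyde, via bis(iminium) salt 8 (not isolated)
Conditions: POCl3 (2.4 equiv), DMF (2.4 equiv), 1,4-dioxane, 0 °C → rt; then ice-water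
Reagents that add atoms: N,N-dimethylformamide, CN(C)C=O (formyl carbons); water, O (formyl oxygens); phosphoryl chloride, O=P(Cl)(Cl)Cl (chloride counter-ions of 8 only)
Why: Twofold Vilsmeier–Haack formylation: phloroglucinol is nucleophilic enough to take up two chloroiminium units, the doubly cationic salt 8 resists a third attack, and water then hydrolyses both iminium groups to aldehydes.

**Step 5**
Reactants: 9 2,4,6-trihydroxybenzene-1,3-dicarbaldehyde; 2 butyryl chloride
Product: 10 5-butanoyl-2,4,6-trihydroxybenzene-1,3-dicarbaldehyde
Conditions: 2 (1.3 equiv), AlCl3 (4 equiv), CH2Cl2/PhNO2, 45 °C; then ice/1 M HCl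
Reagents that add atoms: butyryl chloride (2), CCCC(Cl)=O
Why: Friedel–Crafts acylation (directly or through O-acylation and Fries shift) at the single remaining ring C–H, which three oxygen donors keep reactive, as in the familiar exhaustive acylation of phloroglucinol to triacyl derivatives.

**Step 6**
Reactants: 10 5-butanoyl-2,4,6-trihydroxybenzene-1,3-dicarbaldehyde; 4 benzyl bromide
Product: 11 2,4,6-tris(benzyloxy)-5-butanoylbenzene-1,3-dicarbaldehyde
Conditions: 4 (4 equiv), K2CO3 (6 equiv), DMF, 60 °C
Reagents that add atoms: benzyl bromide (4), BrCc1ccccc1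
Why: Threefold Williamson etherification: the three phenols are vinylogous acids that carbonate deprotonates fully, every ring carbon is already substituted so aromatic C-benzylation is closed off, and benzyl bromide in warm DMF alkylates such carboxylate-like oxygens.

**Step 7**
Reactants: 11 2,4,6-tris(benzyloxy)-5-butanoylbenzene-1,3-dicarbaldehyde
Product: 12 1-[2,4,6-tris(benzyloxy)-3,5-bis(hydroxymethyl)phenyl]butan-1-one
Conditions: NaBH4 (1.0 equiv), THF/MeOH (4:1), −10 °C; then aq. NaHCO3
Reagents that add atoms: none
Why: Chemoselective borohydride reduction: at low temperature hydride adds to the two aldehydes far faster than to the propyl ketone, which is shielded and twisted out of plane by its two ortho benzyloxy groups.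

**Step 8**
Reactants: 12 1-[2,4,6-tris(benzyloxy)-3,5-bis(hydroxymethyl)phenyl]butan-1-one
Product: 13 1-[2,4,6-tris(benzyloxy)-3,5-bis(chloromethyl)phenyl]butan-1-one
Conditions: SOCl2 (2.3 equiv), 2,6-lutidine (2.5 equiv), CH2Cl2, −20 → 0 °C; cold aqueous wash, crude product used at once
Reagents that add atoms: thionyl chloride, O=S(Cl)Cl
Why: Deoxychlorination through the chlorosulfite esters: the ortho, ortho, para alkoxy pattern makes substitution fast in the cold, the hindered base removes HCl without quaternising, and the fully substituted ring prevents self-alkylation of the sensitive dichloride, which is carried on unpurified.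

**Step 9**
Reactants: 13 1-[2,4,6-tris(benzyloxy)-3,5-bis(chloromethyl)phenyl]butan-1-one
Product: 14 1-[2,4,6-tris(benzyloxy)-3,5-bis(chlorozinciomethyl)phenyl]butan-1-one (kept as a decanted, iodine-titrated THF solution)
Conditions: Zn dust (4 equiv, activated with BrCH2CH2Br 5 mol% and Me3SiCl 2 mol%), LiCl (4 equiv), THF, slow addition of 13 at 0 °C, then rt
Reagents that add atoms: zinc, [Zn]
Why: LiCl-assisted oxidative insertion of zinc metal into benzylic C–Cl bonds, a reaction type known to spare ketones; the meta relation of the two arms rules out xylylene formation, and slow addition to excess metal limits Wurtz coupling.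

**Step 10**
Reactants: 14 1-[2,4,6-tris(benzyloxy)-3,5-bis(chlorozinciomethyl)phenyl]butan-1-one (1 equiv); 6 1-[2,4,6-tris(benzyloxy)-3-bromo-5-methylphenyl]butan-1-one (2.3 equiv)
Product: 15 1-[2,4,6-tris(benzyloxy)-3,5-bis{[2,4,6-tris(benzyloxy)-3-butanoyl-5-methylphenyl]methyl}phenyl]butan-1-one (nona-O-benzyl ether of the target)
Conditions: Pd(OAc)2 (5 mol%), SPhos (10 mol%), THF, 50 °C, 14 added by syringe pump to 6 and catalyst; then sat. aq. NH4Cl
Reagents that add atoms: none
Why: Pd(OAc)2 is reduced by a trace of 14 to SPhos-ligated zerovalent palladium, which inserts into the C5–Br bond of 6; transmetalation from a CH2ZnCl arm and reductive elimination from the aryl(benzyl)palladium species give one ring A C5–CH2 bond, and the cycle repeats at the second arm. This is a Negishi sp3–sp2 cross-coupling of the kind established for LiCl-solubilised benzylic zinc chlorides with hindered, electron-rich aryl bromides. No ring is closed and no stereocentre is created. The bridge carbon carries no β-hydrogen, so β-hydride elimination cannot divert the benzylpalladium intermediate, and the mild zinc nucleophile leaves the three hindered ketones and nine benzyl ethers alone. The selectivity needed is cross-coupling over homocoupling together with complete reaction at both arms: the bulky, electron-rich biarylphosphine speeds oxidative addition at the di-ortho-alkoxy bromide, syringe-pump addition keeps 14 dilute, and the excess of 6 drives the second coupling. Regiochemistry is not at issue because only the carbons bearing bromine and zinc can join.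

**Step 11**
Reactants: 15 nona-O-benzyl ether of the target
Product: 16 1-[2,4,6-trihydroxy-3,5-bis[(3-butanoyl-2,4,6-trihydroxy-5-methylphenyl)methyl]phenyl]butan-1-one (CNP0296563.0)
Conditions: H2 (1 atm), Pd/C (10 wt% Pd), THF/MeOH (1:1), rt
Reagents that add atoms: none
Why: Catalytic hydrogenolysis of aryl benzyl ethers under neutral conditions, which avoids the acid or base that could make the methylene bridges migrate, and the hindered (then strongly chelated) ketones are not reduced at one atmosphere.

**Compound list**

1 | 2-methylphloroglucinol | Cc1c(O)cc(O)cc1O | starting material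
2 | butyryl chloride | CCCC(Cl)=O | starting material
3 | 1-(2,4,6-trihydroxy-3-methylphenyl)butan-1-one | CCCC(=O)c1c(O)c(C)c(O)cc1O | intermediate
4 | benzyl bromide | BrCc1ccccc1 | starting material
5 | 1-[2,4,6-tris(benzyloxy)-3-methylphenyl]butan-1-one | CCCC(=O)c1c(OCc2ccccc2)c(C)c(OCc2ccccc2)cc1OCc1ccccc1 | intermediate
6 | 1-[2,4,6-tris(benzyloxy)-3-bromo-5-methylphenyl]butan-1-one | CCCC(=O)c1c(OCc2ccccc2)c(C)c(OCc2ccccc2)c(Br)c1OCc1ccccc1 | intermediate
7 | phloroglucinol | Oc1cc(O)cc(O)c1 | starting material
8 | 2,4,6-trihydroxy-1,3-bis[(dimethyliminio)methyl]benzene dichloride (not isolated) | C[N+](C)=Cc1c(O)cc(O)c(C=[N+](C)C)c1O.[Cl-].[Cl-] | intermediate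
9 | 2,4,6-trihydroxybenzene-1,3-dicarbaldehyde | O=Cc1c(O)cc(O)c(C=O)c1O | intermediate
10 | 5-butanoyl-2,4,6-trihydroxybenzene-1,3-dicarbaldehyde | CCCC(=O)c1c(O)c(C=O)c(O)c(C=O)c1O | intermediate
11 | 2,4,6-tris(benzyloxy)-5-butanoylbenzene-1,3-dicarbaldehyde | CCCC(=O)c1c(OCc2ccccc2)c(C=O)c(OCc2ccccc2)c(C=O)c1OCc1ccccc1 | intermediate
12 | 1-[2,4,6-tris(benzyloxy)-3,5-bis(hydroxymethyl)phenyl]butan-1-one | CCCC(=O)c1c(OCc2ccccc2)c(CO)c(OCc2ccccc2)c(CO)c1OCc1ccccc1 | intermediate
13 | 1-[2,4,6-tris(benzyloxy)-3,5-bis(chloromethyl)phenyl]butan-1-one | CCCC(=O)c1c(OCc2ccccc2)c(CCl)c(OCc2ccccc2)c(CCl)c1OCc1ccccc1 | intermediate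
14 | 1-[2,4,6-tris(benzyloxy)-3,5-bis(chlorozinciomethyl)phenyl]butan-1-one | CCCC(=O)c1c(OCc2ccccc2)c(C[Zn]Cl)c(OCc2ccccc2)c(C[Zn]Cl)c1OCc1ccccc1 | intermediate
15 | 1-[2,4,6-tris(benzyloxy)-3,5-bis{[2,4,6-tris(benzyloxy)-3-butanoyl-5-methylphenyl]methyl}phenyl]butan-1-one | CCCC(=O)c1c(OCc2ccccc2)c(C)c(OCc2ccccc2)c(Cc2c(OCc3ccccc3)c(Cc3c(OCc4ccccc4)c(C)c(OCc4ccccc4)c(C(=O)CCC)c3OCc3ccccc3)c(OCc3ccccc3)c(C(=O)CCC)c2OCc2ccccc2)c1OCc1ccccc1 | intermediate
16 | 1-[2,4,6-trihydroxy-3,5-bis[(3-butanoyl-2,4,6-trihydroxy-5-methylphenyl)methyl]phenyl]butan-1-one | CCCC(=O)c1c(O)c(C)c(O)c(Cc2c(O)c(Cc3c(O)c(C)c(O)c(C(=O)CCC)c3O)c(O)c(C(=O)CCC)c2O)c1O | target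

Total step count: 11. Longest linear sequence: 8 steps (steps 4 to 11, from phloroglucinol 7); the ring A branch adds steps 1 to 3.

**Steps most likely to fail**

Step 10. Oxidative addition at a bromide flanked by two benzyloxy groups may be so slow that homocoupling and protonation of the zinc arms outrun cross-coupling. The sequence could then stall after the first arm. The fallback gives up the organometallic link and forms the same two bonds by Friedel–Crafts benzylation.
- It sets out from diol 12 and arene 5 (2.2 equiv), whose C5–H is the only free position on an activated ring.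
- Sc(OTf)3 (10 mol%) in CH2Cl2/(CF3)2CHOH at 0 °C to rt should ionise the trialkoxybenzylic alcohols, and C5 of 5 traps the cations.
- The route is rejoined at 15. No compound outside the list arises (F0), and steps 3, 8 and 9 are bypassed as well.

Step 9. Three processes threaten the titre of doubly metalated reagent:
- Wurtz-type coupling of the very electron-rich benzylic chloride at the metal surface.
- Incomplete insertion at the second arm.
- Decay of the chloride by ionisation before it is consumed.

The fallback replaces zinc by boron, so that the nucleophile becomes an isolable compound.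
- It sets out from 13. Palladium-catalysed Miyaura borylation of the benzylic chlorides (B2pin2, Pd(dba)2, P(4-MeOC6H4)3, KOAc, toluene, 50 °C) should give the bis(benzylic pinacolboronate) 1-[2,4,6-tris(benzyloxy)-3,5-bis[(4,4,5,5-tetramethyl-1,3,2-dioxaborolan-2-yl)methyl]phenyl]butan-1-one F1.
- Twofold Suzuki–Miyaura coupling of this compound with 6 (Pd(OAc)2, SPhos, K3PO4, toluene/H2O, 80 °C) comes back to the route at 15.

Step 6. Etherification of three chelated, weakly nucleophilic phenoxides may remain incomplete. Dearomatising C-benzylation with subsequent loss of a formyl group may also compete. The fallback sets out from 10 and uses a Mitsunobu etherification (benzyl alcohol, PPh3, DIAD, THF, 0 °C to rt). This activates the alcohol instead of the phenoxide and profits from the high acidity of these phenols. It returns at 11 and makes no compound outside the list (F0).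

**Further compounds**

F0 | step 10 | none | none
F1 | step 9 | 1-[2,4,6-tris(benzyloxy)-3,5-bis[(4,4,5,5-tetramethyl-1,3,2-dioxaborolan-2-yl)methyl]phenyl]butan-1-one | CCCC(=O)c1c(OCc2ccccc2)c(CB2OC(C)(C)C(C)(C)O2)c(OCc2ccccc2)c(CB2OC(C)(C)C(C)(C)O2)c1OCc1ccccc1
F0 | step 6 | none | none
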